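**Retrosynthetic overview**
1. Target 26 ← desilylation of 25 ← ring-closing metathesis of seco-triene 24, forming C4=C5 (Z) and the ten-membered ring (second and last ring formed).
2. 24 ← Mitsunobu esterification of carbinol 23 with tiglic acid (inversion at C8).
3. 23 ← zinc Barbier allylation at C7–C8 joining fragment 2 (bromobutenolide 21: C5–C7, C11–C13) with fragment 1 (enal 11: C8–C10, C1–C4, C14, C15); this sets the 6,7-trans α-methylene lactone.
4. 11 ← Paterson boron aldol (C2–C3) of enone 6 with aldehyde 3, then Evans–Tishchenko reduction (1,3-anti C1/C3, acetate delivered to O3).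
5. 21 ← butenolide ring (first ring formed) by Pd-catalysed carbonylative lactonisation of Z-iodo alcohol 18, made from the kinetically resolved enynol 16.

Assumption: locants C1–C15 are germacrane locants of the target (C12 = lactone carbonyl bound through O to C6, C13 = exocyclic CH2, C14 = methyl on C10, C15 = CH2OH on C4), and the target is taken exactly as the SMILES gives it (1S,3S,6R,7R,8R; 4Z,9E; tiglate 2E).
Abbreviation: TBS = tert-butyl(dimethyl)silyl.

**Fragment 1 (enal 11)**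

Step 1
Reactants: 1 2-methylidenepropane-1,3-diol
Product: 2 2-[(TBS-oxy)methyl]prop-2-en-1-ol
Conditions: NaH (1.0 equiv), THF, 0 °C; TBSCl (1.0 equiv), 23 °C
Reagents that add atoms: tert-butyl(chloro)dimethylsilane (TBSCl) CC(C)(C)[Si](C)(C)Cl
Why: Monosilylation of a symmetric diol through its sparingly soluble monosodium alkoxide (Williamson-type O-silylation) protects one hydroxyl only; no stereocentre is involved.

Step 2
Reactants: 2 2-[(TBS-oxy)methyl]prop-2-en-1-ol
Product: 3 2-[(TBS-oxy)methyl]prop-2-enal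
Conditions: MnO2 (excess), CH2Cl2, 23 °C
Reagents that add atoms: none
Why: MnO2 oxidation of a primary allylic alcohol stops cleanly at the enal and leaves the silyl ether alone.

Step 3
Reactants: 4 2,2-dimethoxyacetaldehyde; 5 3-(triphenyl-λ5-phosphanylidene)butan-2-one
Product: 6 (3E)-5,5-dimethoxy-3-methylpent-3-en-2-one
Conditions: toluene, 80 °C
Reagents that add atoms: none
Why: Wittig olefination with a ketone-stabilised ylide is E-selective, placing the acetal carbon (future C8) trans to the acetyl carbon (future C1) as the 9E alkene requires.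

Step 4
Reactants: 6 (3E)-5,5-dimethoxy-3-methylpent-3-en-2-one; 3 2-[(TBS-oxy)methyl]prop-2-enal
Product: 8 (2E,6S)-7-[(TBS-oxy)methyl]-6-hydroxy-1,1-dimethoxy-3-methylocta-2,7-dien-4-one, via boron enolate 7 (not isolated)
Conditions: (+)-Ipc2BCl, Et3N, Et2O, 0 °C; then 3, −78 → −20 °C; H2O2, MeOH, pH 7 buffer, 0 °C
Reagents that add atoms: none
Why: Paterson boron aldol reaction, in which the methyl-side enol diisopinocampheylborinate adds to the Si face of aldehyde 3 under control of the isopinocampheyl ligands and sets C3 as S (reagent control, typically 75–90% ee).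

Step 5
Reactants: 8 (2E,6S)-7-[(TBS-oxy)methyl]-6-hydroxy-1,1-dimethoxy-3-methylocta-2,7-dien-4-one
Product: 9 (2E,4S,6S)-7-[(TBS-oxy)methyl]-4-hydroxy-1,1-dimethoxy-3-methylocta-2,7-dien-6-yl acetate
Conditions: SmI2 (0.3 equiv, pre-aged with MeCHO), MeCHO (8 equiv), THF, −10 °C
Reagents that add atoms: acetaldehyde CC=O
Why: Evans–Tishchenko reduction, in which the samarium-bound hemiacetal of O3 and acetaldehyde transfers hydride to the C1 ketone through a chair six-membered transition state, giving the 1,3-anti product (C1 S) with the acetate left on O3.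

Step 6
Reactants: 9 (2E,4S,6S)-7-[(TBS-oxy)methyl]-4-hydroxy-1,1-dimethoxy-3-methylocta-2,7-dien-6-yl acetate
Product: 10 (2E,4S,6S)-4-(TBS-oxy)-7-[(TBS-oxy)methyl]-1,1-dimethoxy-3-methylocta-2,7-dien-6-yl acetate
Conditions: TBSOTf, 2,6-lutidine, CH2Cl2, −78 °C
Reagents that add atoms: tert-butyldimethylsilyl trifluoromethanesulfonate CC(C)(C)[Si](C)(C)OS(=O)(=O)C(F)(F)F
Why: Fast low-temperature O-silylation of the C1 hydroxyl outruns 1,3-acetyl migration and does not touch the acetal or acetate.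

Step 7
Reactants: 10 (2E,4S,6S)-4-(TBS-oxy)-7-[(TBS-oxy)methyl]-1,1-dimethoxy-3-methylocta-2,7-dien-6-yl acetate
Product: 11 (2E,4S,6S)-4-(TBS-oxy)-7-[(TBS-oxy)methyl]-3-methyl-1-oxoocta-2,7-dien-6-yl acetate (fragment 1)
Conditions: pyridinium 4-toluenesulfonate (cat.), acetone/H2O 9:1, 23 °C
Reagents that add atoms: water O
Why: Mild acid-catalysed acetal hydrolysis unmasks the conjugated E-enal (the thermodynamically preferred geometry) while TBS ethers and the acetate survive.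

**Fragment 2 (bromobutenolide 21)**

Step 8
Reactants: 12 tert-butyl(dimethyl)(prop-2-yn-1-yloxy)silane; 13 prop-2-enal (acrolein)
Product: 15 rac-6-(TBS-oxy)hex-1-en-4-yn-3-ol, via lithium acetylide 14 (not isolated)
Conditions: n-BuLi, THF, −78 °C; then 13, −78 °C; H2O
Reagents that add atoms: none
Why: 1,2-Addition of a lithium acetylide to acrolein at low temperature gives the racemic vinyl alkynyl carbinol.

Step 9
Reactants: 15 rac-6-(TBS-oxy)hex-1-en-4-yn-3-ol
Product: 16 (3R)-6-(TBS-oxy)hex-1-en-4-yn-3-ol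
Conditions: Ti(OiPr)4 (0.15 equiv), D-(−)-diisopropyl tartrate (0.2 equiv), t-BuOOH (0.6 equiv), 4 Å sieves, CH2Cl2, −20 °C
Reagents that add atoms: none
Why: Sharpless kinetic resolution, in which the titanium tartrate catalyst epoxidises the S-enantiomer much faster, so the R-alcohol (future C6) is recovered in high ee at up to 50% yield.

Step 10
Reactants: 16 (3R)-6-(TBS-oxy)hex-1-en-4-yn-3-ol
Product: 18 (3R,4Z)-6-(TBS-oxy)-5-iodohexa-1,4-dien-3-ol, via alkenylaluminate 17 (not isolated)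
Conditions: NaAlH2(OCH2CH2OCH3)2, THF, 0 → 23 °C; then I2, −78 °C
Reagents that add atoms: iodine II
Why: Hydroxyl-directed trans-hydroalumination puts aluminium on the distal alkyne carbon in a five-membered aluminate, and iodinolysis with retention gives the Z-vinyl iodide with iodine cis to the carbinol; C6 is untouched.

Step 11
Reactants: 18 (3R,4Z)-6-(TBS-oxy)-5-iodohexa-1,4-dien-3-ol
Product: 19 (5R)-3-[(TBS-oxy)methyl]-5-ethenylfuran-2(5H)-one
Conditions: Pd(PPh3)2Cl2 (5 mol %), CO (1 atm), iPr2NEt, THF, 45 °C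
Reagents that add atoms: carbon monoxide [C-]#[O+]
Why: Palladium-catalysed carbonylative lactonisation, in which zerovalent palladium inserts into the C–I bond, CO insertion gives an acylpalladium, and the cis hydroxyl captures it; the C6–O bond is not broken, so configuration is retained.

Step 12
Reactants: 19 (5R)-3-[(TBS-oxy)methyl]-5-ethenylfuran-2(5H)-one
Product: 20 (5R)-5-ethenyl-3-(hydroxymethyl)furan-2(5H)-one
Conditions: aq. HF, MeCN, 0 °C
Reagents that add atoms: none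
Why: Acidic fluoride desilylation frees the primary alcohol without the base that could deprotonate the γ-position of the vinyl butenolide.

Step 13
Reactants: 20 (5R)-5-ethenyl-3-(hydroxymethyl)furan-2(5H)-one
Product: 21 (5R)-3-(bromomethyl)-5-ethenylfuran-2(5H)-one (fragment 2)
Conditions: CBr4, PPh3, CH2Cl2, 0 °C
Reagents that add atoms: carbon tetrabromide BrC(Br)(Br)Br
Why: Appel bromination converts the primary allylic alcohol to the bromide under neutral conditions.

**Union and ring closure**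

Step 14
Reactants: 21 (5R)-3-(bromomethyl)-5-ethenylfuran-2(5H)-one; 11 (2E,4S,6S)-4-(TBS-oxy)-7-[(TBS-oxy)methyl]-3-methyl-1-oxoocta-2,7-dien-6-yl acetate
Product: 23 (4R,5R)-4-[(1S,2E,4S,6S)-6-acetoxy-4-(TBS-oxy)-7-[(TBS-oxy)methyl]-1-hydroxy-3-methylocta-2,7-dien-1-yl]-5-ethenyl-3-methylideneoxolan-2-one, via allylzinc bromide 22 (not isolated)
Conditions: Zn dust, THF/sat. aq. NH4Cl, 0 → 23 °C
Reagents that add atoms: none
Why: Zinc Barbier allylation, in which the allylzinc reacts at its γ-carbon (C7) through a closed chair transition state on the face anti to the C6 vinyl group (6,7-trans) with the aldehyde residue equatorial, giving the exocyclic methylene lactone and the 8S carbinol.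

Step 15
Reactants: 23 (4R,5R)-4-[(1S,2E,4S,6S)-6-acetoxy-4-(TBS-oxy)-7-[(TBS-oxy)methyl]-1-hydroxy-3-methylocta-2,7-dien-1-yl]-5-ethenyl-3-methylideneoxolan-2-one
Product: 24 (1R,2E,4S,6S)-6-acetoxy-4-(TBS-oxy)-7-[(TBS-oxy)methyl]-1-[(2R,3S)-2-ethenyl-4-methylidene-5-oxooxolan-3-yl]-3-methylocta-2,7-dien-1-yl (2E)-2-methylbut-2-enoate
Conditions: tiglic acid, PPh3, DIAD, toluene, 0 → 23 °C
Reagents that add atoms: tiglic acid C/C=C(\C)C(=O)O
Why: Mitsunobu esterification, in which SN2 displacement of the oxyphosphonium by tiglate inverts C8 from S to R and installs the tigloyl ester in one operation (the lactone carbon label changes to 3S only through CIP priorities).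

Step 16
Reactants: 24 (1R,2E,4S,6S)-6-acetoxy-4-(TBS-oxy)-7-[(TBS-oxy)methyl]-1-[(2R,3S)-2-ethenyl-4-methylidene-5-oxooxolan-3-yl]-3-methylocta-2,7-dien-1-yl (2E)-2-methylbut-2-enoate
Product: 25 (1S,3S,4Z,6R,7R,8R,9E)-3-acetoxy-1,15-bis(TBS-oxy)-8-{[(2E)-2-methylbut-2-enoyl]oxy}germacra-4,9,11(13)-trien-12,6-olide
Conditions: second-generation Grubbs catalyst [RuCl2(=CHPh)(PCy3)(H2IMes)] (15 mol %), toluene (1 mM), 80 °C
Reagents that add atoms: none
Why: Ring-closing metathesis of the C5 vinyl with the C4 methylidene at high dilution closes the ten-membered ring; the cis (4Z) ring olefin is the less strained partner of the 9E alkene, and the conjugated or trisubstituted alkenes do not engage the ruthenium carbene.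

Step 17
Reactants: 25 (1S,3S,4Z,6R,7R,8R,9E)-3-acetoxy-1,15-bis(TBS-oxy)-8-{[(2E)-2-methylbut-2-enoyl]oxy}germacra-4,9,11(13)-trien-12,6-olide
Product: 26 (1S,3S,4Z,6R,7R,8R,9E)-3-acetoxy-1,15-dihydroxy-8-{[(2E)-2-methylbut-2-enoyl]oxy}germacra-4,9,11(13)-trien-12,6-olide (CNP0153210.7)
Conditions: HF·pyridine, pyridine/THF, 0 → 23 °C
Reagents that add atoms: none
Why: Buffered fluoride desilylation removes both TBS ethers without acyl migration, ester cleavage or conjugate addition to the α-methylene lactone.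

**Compound list**
1 | 2-methylidenepropane-1,3-diol | C=C(CO)CO | starting material
2 | 2-[(TBS-oxy)methyl]prop-2-en-1-ol | C=C(CO)CO[Si](C)(C)C(C)(C)C | intermediate
3 | 2-[(TBS-oxy)methyl]prop-2-enal | C=C(C=O)CO[Si](C)(C)C(C)(C)C | intermediate
4 | 2,2-dimethoxyacetaldehyde | COC(OC)C=O | starting material
5 | 3-(triphenyl-λ5-phosphanylidene)butan-2-one | CC(=O)C(C)=P(c1ccccc1)(c1ccccc1)c1ccccc1 | starting material
6 | (3E)-5,5-dimethoxy-3-methylpent-3-en-2-one | CC(=O)/C(C)=C/C(OC)OC | intermediate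
7 | (3E)-5,5-dimethoxy-3-methylpenta-1,3-dien-2-yl diisopinocampheylborinate (boron enolate, not isolated) | C=C(OB([C@H]1C[C@H]2C[C@@H]([C@@H]1C)C2(C)C)[C@H]1C[C@H]2C[C@@H]([C@@H]1C)C2(C)C)/C(C)=C/C(OC)OC | intermediate
8 | (2E,6S)-7-[(TBS-oxy)methyl]-6-hydroxy-1,1-dimethoxy-3-methylocta-2,7-dien-4-one | COC(OC)/C=C(\C)C(=O)C[C@H](O)C(=C)CO[Si](C)(C)C(C)(C)C | intermediate
9 | (2E,4S,6S)-7-[(TBS-oxy)methyl]-4-hydroxy-1,1-dimethoxy-3-methylocta-2,7-dien-6-yl acetate | COC(OC)/C=C(\C)[C@@H](O)C[C@H](OC(C)=O)C(=C)CO[Si](C)(C)C(C)(C)C | intermediate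
10 | (2E,4S,6S)-4-(TBS-oxy)-7-[(TBS-oxy)methyl]-1,1-dimethoxy-3-methylocta-2,7-dien-6-yl acetate | COC(OC)/C=C(\C)[C@@H](O[Si](C)(C)C(C)(C)C)C[C@H](OC(C)=O)C(=C)CO[Si](C)(C)C(C)(C)C | intermediate
11 | (2E,4S,6S)-4-(TBS-oxy)-7-[(TBS-oxy)methyl]-3-methyl-1-oxoocta-2,7-dien-6-yl acetate (fragment 1) | O=C/C=C(\C)[C@@H](O[Si](C)(C)C(C)(C)C)C[C@H](OC(C)=O)C(=C)CO[Si](C)(C)C(C)(C)C | intermediate
12 | tert-butyl(dimethyl)(prop-2-yn-1-yloxy)silane | C#CCO[Si](C)(C)C(C)(C)C | starting material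
13 | prop-2-enal (acrolein) | C=CC=O | starting material
14 | [3-(TBS-oxy)prop-1-yn-1-yl]lithium (lithium acetylide, not isolated) | [Li]C#CCO[Si](C)(C)C(C)(C)C | intermediate
15 | rac-6-(TBS-oxy)hex-1-en-4-yn-3-ol | C=CC(O)C#CCO[Si](C)(C)C(C)(C)C | intermediate
16 | (3R)-6-(TBS-oxy)hex-1-en-4-yn-3-ol | C=C[C@@H](O)C#CCO[Si](C)(C)C(C)(C)C | intermediate
17 | sodium (5R)-5-ethenyl-2,2-bis(2-methoxyethoxy)-3-[(TBS-oxy)methyl]-2,5-dihydro-1,2-oxaaluminol-2-uide (alkenylaluminate, not isolated) | [Na+].C=C[C@H]1O[Al-](OCCOC)(OCCOC)C(CO[Si](C)(C)C(C)(C)C)=C1 | intermediate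
18 | (3R,4Z)-6-(TBS-oxy)-5-iodohexa-1,4-dien-3-ol | C=C[C@@H](O)/C=C(\I)CO[Si](C)(C)C(C)(C)C | intermediate
19 | (5R)-3-[(TBS-oxy)methyl]-5-ethenylfuran-2(5H)-one | C=C[C@H]1OC(=O)C(CO[Si](C)(C)C(C)(C)C)=C1 | intermediate
20 | (5R)-5-ethenyl-3-(hydroxymethyl)furan-2(5H)-one | C=C[C@H]1OC(=O)C(CO)=C1 | intermediate
21 | (5R)-3-(bromomethyl)-5-ethenylfuran-2(5H)-one (fragment 2) | C=C[C@H]1OC(=O)C(CBr)=C1 | intermediate
22 | {[(5R)-5-ethenyl-2-oxo-2,5-dihydrofuran-3-yl]methyl}zinc bromide (allylzinc bromide, not isolated) | C=C[C@H]1OC(=O)C(C[Zn]Br)=C1 | intermediate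
23 | (4R,5R)-4-[(1S,2E,4S,6S)-6-acetoxy-4-(TBS-oxy)-7-[(TBS-oxy)methyl]-1-hydroxy-3-methylocta-2,7-dien-1-yl]-5-ethenyl-3-methylideneoxolan-2-one | C=C1C(=O)O[C@H](C=C)[C@H]1[C@@H](O)/C=C(\C)[C@@H](O[Si](C)(C)C(C)(C)C)C[C@H](OC(C)=O)C(=C)CO[Si](C)(C)C(C)(C)C | intermediate
24 | (1R,2E,4S,6S)-6-acetoxy-4-(TBS-oxy)-7-[(TBS-oxy)methyl]-1-[(2R,3S)-2-ethenyl-4-methylidene-5-oxooxolan-3-yl]-3-methylocta-2,7-dien-1-yl (2E)-2-methylbut-2-enoate | C=C1C(=O)O[C@H](C=C)[C@H]1[C@H](OC(=O)/C(C)=C/C)/C=C(\C)[C@@H](O[Si](C)(C)C(C)(C)C)C[C@H](OC(C)=O)C(=C)CO[Si](C)(C)C(C)(C)C | intermediate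
25 | (1S,3S,4Z,6R,7R,8R,9E)-3-acetoxy-1,15-bis(TBS-oxy)-8-{[(2E)-2-methylbut-2-enoyl]oxy}germacra-4,9,11(13)-trien-12,6-olide | C=C1C(=O)O[C@@H]2/C=C(/CO[Si](C)(C)C(C)(C)C)[C@@H](OC(C)=O)C[C@H](O[Si](C)(C)C(C)(C)C)/C(C)=C/[C@@H](OC(=O)/C(C)=C/C)[C@@H]12 | intermediate
26 | (1S,3S,4Z,6R,7R,8R,9E)-3-acetoxy-1,15-dihydroxy-8-{[(2E)-2-methylbut-2-enoyl]oxy}germacra-4,9,11(13)-trien-12,6-olide (CNP0153210.7) | C=C1C(=O)O[C@@H]2/C=C(/CO)[C@@H](OC(C)=O)C[C@H](O)/C(C)=C/[C@@H](OC(=O)/C(C)=C/C)[C@@H]12 | target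

**Step count**
Total: 17 steps. Longest linear sequence: 10 steps (1, 2, 4, 5, 6, 7, 14, 15, 16, 17; the branch 8–13 followed by 14–17 is equally long), i.e. 10/17 of the total.

**Three steps most likely to fail**

Step 16 (ring-closing metathesis). The 1,1-disubstituted C4 alkene sits between two oxygenated allylic carbons, a medium ring with a trisubstituted olefin must form, and dimerisation or the 4E isomer may compete. Fallback: set out from 24 and remove both silyl ethers first (HF·pyridine) to give the diol (1R,2E,4S,6S)-6-acetoxy-1-[(2R,3S)-2-ethenyl-4-methylidene-5-oxooxolan-3-yl]-4-hydroxy-7-(hydroxymethyl)-3-methylocta-2,7-dien-1-yl (2E)-2-methylbut-2-enoate F1. The metathesis then becomes the last step and is run on F1, where the small free allylic C15 hydroxyl can assist the ruthenium carbene instead of a bulky silyl ether shielding the alkene. This comes back to the route directly at 26, bypassing 25.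

Step 15 (Mitsunobu inversion). C8 is a hindered secondary allylic carbinol next to the lactone ring, so elimination, SN2′ attack or retention through an allyl cation are possible. Fallback: set out from 23 and invert by redox instead of substitution. Dess–Martin oxidation gives the enone (2E,4S,6S)-4-(TBS-oxy)-7-[(TBS-oxy)methyl]-1-[(2R,3S)-2-ethenyl-4-methylidene-5-oxooxolan-3-yl]-3-methyl-1-oxoocta-2,7-dien-6-yl acetate F2. Reagent-controlled reduction with (R)-2-methyl-CBS-oxazaborolidine and catecholborane (alkenyl as the large group) gives the 8R epimer of 23, (4R,5R)-4-[(1R,2E,4S,6S)-6-acetoxy-4-(TBS-oxy)-7-[(TBS-oxy)methyl]-1-hydroxy-3-methylocta-2,7-dien-1-yl]-5-ethenyl-3-methylideneoxolan-2-one F3. F3 is esterified with retention (tiglic acid, 2,4,6-trichlorobenzoyl chloride, Et3N, 4-dimethylaminopyridine), which comes back to the route at 24. The same end of this path also serves if the Barbier step should deliver the 8R carbinol directly.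

Step 5 (Evans–Tishchenko reduction). Hydride transfer to a conjugated ketone can be slow, and the acetate can migrate from O3 to O1. Fallback: set out from 8, acetylate O3 first (Ac2O, pyridine, 0 °C) to give the β-acetoxy enone (2E,6S)-7-[(TBS-oxy)methyl]-1,1-dimethoxy-3-methyl-4-oxoocta-2,7-dien-6-yl acetate F4. C1 is then set by reagent control rather than intramolecular delivery, using (R)-2-methyl-CBS-oxazaborolidine and catecholborane at −78 °C (1,2-reduction, alkenyl as the large group, giving 1S). This comes back to the route at 9.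

**Further compounds**
F1 | step 16 | (1R,2E,4S,6S)-6-acetoxy-1-[(2R,3S)-2-ethenyl-4-methylidene-5-oxooxolan-3-yl]-4-hydroxy-7-(hydroxymethyl)-3-methylocta-2,7-dien-1-yl (2E)-2-methylbut-2-enoate | C=C1C(=O)O[C@H](C=C)[C@H]1[C@H](OC(=O)/C(C)=C/C)/C=C(\C)[C@@H](O)C[C@H](OC(C)=O)C(=C)CO
F2 | step 15 | (2E,4S,6S)-4-(TBS-oxy)-7-[(TBS-oxy)methyl]-1-[(2R,3S)-2-ethenyl-4-methylidene-5-oxooxolan-3-yl]-3-methyl-1-oxoocta-2,7-dien-6-yl acetate | C=C1C(=O)O[C@H](C=C)[C@H]1C(=O)/C=C(\C)[C@@H](O[Si](C)(C)C(C)(C)C)C[C@H](OC(C)=O)C(=C)CO[Si](C)(C)C(C)(C)C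
F3 | step 15 | (4R,5R)-4-[(1R,2E,4S,6S)-6-acetoxy-4-(TBS-oxy)-7-[(TBS-oxy)methyl]-1-hydroxy-3-methylocta-2,7-dien-1-yl]-5-ethenyl-3-methylideneoxolan-2-one | C=C1C(=O)O[C@H](C=C)[C@H]1[C@H](O)/C=C(\C)[C@@H](O[Si](C)(C)C(C)(C)C)C[C@H](OC(C)=O)C(=C)CO[Si](C)(C)C(C)(C)C
F4 | step 5 | (2E,6S)-7-[(TBS-oxy)methyl]-1,1-dimethoxy-3-methyl-4-oxoocta-2,7-dien-6-yl acetate | COC(OC)/C=C(\C)C(=O)C[C@H](OC(C)=O)C(=C)CO[Si](C)(C)C(C)(C)C
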